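**Plan**

1. Numbering: ring B is the central ring (C1/C4 aryloxy, C2/C5 OH, C3/C6 Br). Each outer ring runs C1' (ether carbon), C2' and C3' (Br), C4' (OH), C5' (Br), C6' (H). The enabling feature is that in both outer rings the ether carbon C1' sits para to the oxygenated C4', the 1,4-pattern that a 2-oxybutadiene (C6'=C1'(O)–C2'=C3') produces with an acyl alkyne delivering C4' and C5'.
2. Retrosynthesis: the C2/C5 hydroxyls are traced back to methyl ethers, the eight C–Br bonds are removed, and each C4'–O bond is traced back to C4'–acetyl (Baeyer–Villiger). After two hydrogens are added back per outer ring, C3'–C4' and C5'–C6' of both rings are cut. This leaves a bis(buta-1,3-dien-2-yl) ether of 2,5-dimethoxyhydroquinone and two molecules of but-3-yn-2-one; the dienyl ethers go back to acrylate esters.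
3. Forward: ring B is bought as the quinone. Both outer rings arise together in one double Diels–Alder reaction and are then aromatised and oxidised to aryl acetates. Bromination is staged: ring B and C2' while the outer oxygen is an acetate, then C3'/C5' once the phenol is free. Demethylation ends the route.
4. Stereochemistry: the target is achiral, with no stereocentre and no stereogenic double bond. Only regiochemistry needs control (para cycloaddition; aryloxy-over-acetoxy and then hydroxyl direction of the brominations).

Key step: step 4

Remark: the target is centrosymmetric, so both halves are treated alike and every two-fold operation is counted as a single step.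

**Route**

Step 1
Reactants: 1 2,5-dimethoxy-1,4-benzoquinone
Product: 2 2,5-dimethoxybenzene-1,4-diol
Conditions: Na2S2O4 (excess), THF/H2O, rt, under N2
Reagents that add atoms: none
Why: Reduction of a p-benzoquinone to its hydroquinone by Na2S2O4 is a fast two-electron transfer (quinone reduction) that leaves the methyl ethers untouched.

Step 2
Reactants: 2 2,5-dimethoxybenzene-1,4-diol; 3 acryloyl chloride
Product: 4 2,5-dimethoxy-1,4-phenylene diacrylate
Conditions: 3 (2.4 equiv), Et3N, BHT (trace), CH2Cl2, 0 °C to rt, under N2
Reagents that add atoms: none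
Why: O-acylation of a phenol by an acid chloride with an amine base (Schotten–Baumann-type esterification) should outpace conjugate addition at 0 °C, and BHT holds back radical polymerisation of the acrylate.

Step 3
Reactants: 4 2,5-dimethoxy-1,4-phenylene diacrylate
Product: 5 1,4-bis(buta-1,3-dien-2-yloxy)-2,5-dimethoxybenzene
Conditions: Tebbe reagent Cp2Ti(μ-CH2)(μ-Cl)AlMe2 (2.5 equiv), pyridine (cat.), THF/toluene, −40 °C to rt; aq. NaOH quench; filtration through basic Al2O3
Reagents that add atoms: Tebbe reagent Cp2Ti(μ-CH2)(μ-Cl)AlMe2, C[Al](C)C[Ti](Cl)(C1C=CC=C1)C1C=CC=C1 (cyclopentadienyl rings drawn σ-bonded, chloride bridge drawn open)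
Why: Tebbe carbonyl methylenation: the titanium methylidene Cp2Ti=CH2 adds across each ester C=O to an oxatitanacyclobutane that collapses to the enol ether; aryl esters and conjugated esters are established substrates, and the non-basic reagent should cause neither ester cleavage nor Michael addition.

Step 4
Reactants: 5 1,4-bis(buta-1,3-dien-2-yloxy)-2,5-dimethoxybenzene; 6 but-3-yn-2-one
Product: 7 1,4-bis[(4-acetylcyclohexa-1,4-dien-1-yl)oxy]-2,5-dimethoxybenzene
Conditions: 6 (5 equiv), BHT (cat.), toluene, 100 °C, sealed tube, base-washed glassware; excess 6 removed in vacuo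
Reagents that add atoms: none
Why: Each dienyl ether arm should react with the ynone in a concerted, asynchronous, normal-electron-demand [4+2] cycloaddition, the reaction type well established for 2-alkoxy- and 2-silyloxybutadienes with alkynyl ketones. Each outer ring is closed by this intermolecular suprafacial [4π+2π] addition, which forms C3'–C4' and C5'–C6' in one event and leaves a cyclohexa-1,4-diene with the ether oxygen on C1' and acetyl on C4'. No stereocentre is created. The selectivity required is para over meta orientation on both arms: the oxygen on C1' puts the largest HOMO coefficient on the neighbouring terminus C6', which bonds to the ynone β-carbon C5' (largest LUMO coefficient), so that C3' joins the acyl-bearing carbon C4'. The tetraoxygenated ring B keeps both dienes electron-rich, and BHT with a moderate temperature should hold back polymerisation of diene and ynone.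

Step 5
Reactants: 7 1,4-bis[(4-acetylcyclohexa-1,4-dien-1-yl)oxy]-2,5-dimethoxybenzene
Product: 8 1,4-bis(4-acetylphenoxy)-2,5-dimethoxybenzene
Conditions: DDQ (2.2 equiv), toluene, rt
Reagents that add atoms: none
Why: Quinone dehydrogenation: DDQ abstracts hydride from a doubly allylic CH2 of each cyclohexa-1,4-diene and the arenium ion loses a proton, an aromatisation expected to be much faster than any oxidation of ring B.

Step 6
Reactants: 8 1,4-bis(4-acetylphenoxy)-2,5-dimethoxybenzene
Product: 9 1,4-bis(4-acetoxyphenoxy)-2,5-dimethoxybenzene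
Conditions: mCPBA (3 equiv), CH2Cl2, 0 °C to 40 °C
Reagents that add atoms: mCPBA, OOC(=O)c1cccc(Cl)c1
Why: Baeyer–Villiger oxidation: in the Criegee intermediate the electron-rich 4-aryloxyphenyl group migrates in preference to methyl, as is the rule for 4-alkoxy- and 4-aryloxyacetophenones, giving the aryl acetate.

Step 7
Reactants: 9 1,4-bis(4-acetoxyphenoxy)-2,5-dimethoxybenzene
Product: 10 1,4-bis(4-acetoxy-2-bromophenoxy)-2,5-dibromo-3,6-dimethoxybenzene
Conditions: Br2 (4.4 equiv), NaOAc, AcOH, rt to 50 °C; aq. Na2S2O3 quench
Reagents that add atoms: bromine, BrBr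
Why: Electrophilic aromatic bromination: ring B, with four oxygen substituents, should take bromine at its two free positions C3 and C6, and each outer ring should then be brominated once at C2' because aryloxy is a far stronger ortho director than acetoxy (the preference shown by 4-alkoxyphenyl acetates), the first bromine deactivating the ring against a second.

Step 8
Reactants: 10 1,4-bis(4-acetoxy-2-bromophenoxy)-2,5-dibromo-3,6-dimethoxybenzene
Product: 11 1,4-bis(2-bromo-4-hydroxyphenoxy)-2,5-dibromo-3,6-dimethoxybenzene
Conditions: K2CO3 (cat.), MeOH/THF, 0 °C to rt, under N2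
Reagents that add atoms: none
Why: Base-catalysed transesterification (methanolysis) of aryl acetates is fast at room temperature and should touch neither the aryl bromides nor the ether links.

Step 9
Reactants: 11 1,4-bis(2-bromo-4-hydroxyphenoxy)-2,5-dibromo-3,6-dimethoxybenzene
Product: 12 1,4-bis(2,3,5-tribromo-4-hydroxyphenoxy)-2,5-dibromo-3,6-dimethoxybenzene
Conditions: Br2 (4.2 equiv), CH2Cl2/AcOH (anhydrous), 0 °C
Reagents that add atoms: bromine, BrBr
Why: Electrophilic bromination of a phenol goes to both positions ortho to the hydroxyl (C3' and C5'), the para position being blocked by the ether oxygen, while C6' is meta to OH and should stay free with a stoichiometric charge of bromine.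

Step 10
Reactants: 12 1,4-bis(2,3,5-tribromo-4-hydroxyphenoxy)-2,5-dibromo-3,6-dimethoxybenzene
Product: 13 3,6-dibromo-2,5-bis(2,3,5-tribromo-4-hydroxyphenoxy)benzene-1,4-diol (CNP0163357.0)
Conditions: BBr3 (excess), CH2Cl2, −78 °C to rt; then H2O
Reagents that add atoms: none
Why: Lewis-acid ether cleavage: BBr3 coordinates each methoxy oxygen and bromide attacks the methyl carbon by SN2, which cleaves alkyl aryl ethers but cannot cleave the diaryl ether links, whose carbons are sp2.

**Compound list**

1 | 2,5-dimethoxy-1,4-benzoquinone | COC1=CC(=O)C(OC)=CC1=O | starting material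
2 | 2,5-dimethoxybenzene-1,4-diol | COc1cc(O)c(OC)cc1O | intermediate
3 | acryloyl chloride | C=CC(=O)Cl | starting material
4 | 2,5-dimethoxy-1,4-phenylene diacrylate | COc1cc(OC(=O)C=C)c(OC)cc1OC(=O)C=C | intermediate
5 | 1,4-bis(buta-1,3-dien-2-yloxy)-2,5-dimethoxybenzene | COc1cc(OC(=C)C=C)c(OC)cc1OC(=C)C=C | intermediate
6 | but-3-yn-2-one | CC(=O)C#C | starting material
7 | 1,4-bis[(4-acetylcyclohexa-1,4-dien-1-yl)oxy]-2,5-dimethoxybenzene | CC(=O)C1=CCC(Oc2cc(OC)c(OC3=CCC(C(C)=O)=CC3)cc2OC)=CC1 | intermediate
8 | 1,4-bis(4-acetylphenoxy)-2,5-dimethoxybenzene | CC(=O)c1ccc(Oc2cc(OC)c(Oc3ccc(C(C)=O)cc3)cc2OC)cc1 | intermediate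
9 | 1,4-bis(4-acetoxyphenoxy)-2,5-dimethoxybenzene | CC(=O)Oc1ccc(Oc2cc(OC)c(Oc3ccc(OC(C)=O)cc3)cc2OC)cc1 | intermediate
10 | 1,4-bis(4-acetoxy-2-bromophenoxy)-2,5-dibromo-3,6-dimethoxybenzene | CC(=O)Oc1ccc(Oc2c(OC)c(Br)c(Oc3ccc(OC(C)=O)cc3Br)c(OC)c2Br)c(Br)c1 | intermediate
11 | 1,4-bis(2-bromo-4-hydroxyphenoxy)-2,5-dibromo-3,6-dimethoxybenzene | Oc1ccc(Oc2c(OC)c(Br)c(Oc3ccc(O)cc3Br)c(OC)c2Br)c(Br)c1 | intermediate
12 | 1,4-bis(2,3,5-tribromo-4-hydroxyphenoxy)-2,5-dibromo-3,6-dimethoxybenzene | Oc1c(Br)cc(Oc2c(OC)c(Br)c(Oc3cc(Br)c(O)c(Br)c3Br)c(OC)c2Br)c(Br)c1Br | intermediate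
13 | 3,6-dibromo-2,5-bis(2,3,5-tribromo-4-hydroxyphenoxy)benzene-1,4-diol | Oc1c(Br)cc(Oc2c(O)c(Br)c(Oc3cc(Br)c(O)c(Br)c3Br)c(O)c2Br)c(Br)c1Br | target

**Step count**

Total steps: 10. Longest linear sequence: 10 steps (from 1 to 13).

**Steps most likely to fail**

Step 3. The titanium methylidene may engage the acrylate C=C, or the aryl acrylate and the dienyl ether may polymerise under the Lewis-acidic conditions, so that clean double methylenation is lost. The fallback masks the vinyl group during methylenation. It sets out from 2, which is acylated with 3-chloropropanoyl chloride and pyridine in CH2Cl2 at 0 °C to give 2,5-dimethoxy-1,4-phenylene bis(3-chloropropanoate) F1. Methylenation of this saturated ester with Cp2Ti(μ-CH2)(μ-Cl)AlMe2 should give 1,4-bis[(4-chlorobut-1-en-2-yl)oxy]-2,5-dimethoxybenzene F2. E2 elimination of HCl toward the allylic hydrogens with KOtBu in THF then unveils both dienes, and the route is rejoined at 5.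

Step 4. The double cycloaddition may stall after one arm through thermal oligomerisation of the dienyl ether or the ynone, or meta attack on one arm may give regioisomer mixtures that multiply over two reacting sites. The fallback gives up ring construction for these two rings and forms the diaryl ether bonds directly. From 2, a double nucleophilic aromatic substitution on 1-(4-fluorophenyl)ethan-1-one (K2CO3, DMSO, 130 °C, under N2) should give 8, where the route is rejoined; this detour makes no compound outside the list (F0).

Step 7. Bromination may stray to C3' (ortho to acetoxy), run on to C6', or be preceded by acetate loss under HBr so that the freed phenol takes over the direction. The fallback moves the C2' bromine to the end. From 9, NBS (2 equiv) in MeCN at rt should brominate only ring B and give 1,4-bis(4-acetoxyphenoxy)-2,5-dibromo-3,6-dimethoxybenzene F3. Methanolysis with K2CO3 (cat.) in MeOH gives 1,4-bis(4-hydroxyphenoxy)-2,5-dibromo-3,6-dimethoxybenzene F4. Br2 (6 equiv) in AcOH, first at rt to fill C3' and C5' and then at 60 °C, adds the third bromine of each outer ring; at that stage C2' and C6' are equivalent, so only the degree of bromination has to be held by stoichiometry. The route is rejoined at 12.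

**Further compounds**

F1 | step 3 | 2,5-dimethoxy-1,4-phenylene bis(3-chloropropanoate) | COc1cc(OC(=O)CCCl)c(OC)cc1OC(=O)CCCl
F2 | step 3 | 1,4-bis[(4-chlorobut-1-en-2-yl)oxy]-2,5-dimethoxybenzene | COc1cc(OC(=C)CCCl)c(OC)cc1OC(=C)CCCl
F0 | step 4 | none | none
F3 | step 7 | 1,4-bis(4-acetoxyphenoxy)-2,5-dibromo-3,6-dimethoxybenzene | CC(=O)Oc1ccc(Oc2c(OC)c(Br)c(Oc3ccc(OC(C)=O)cc3)c(OC)c2Br)cc1
F4 | step 7 | 1,4-bis(4-hydroxyphenoxy)-2,5-dibromo-3,6-dimethoxybenzene | Oc1ccc(Oc2c(OC)c(Br)c(Oc3ccc(O)cc3)c(OC)c2Br)cc1
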